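**Retrosynthetic overview**

- The last bond of the skeleton to be made is the diaryl ether C–O bond. It joins the oxygen of ring A that is meta to the side chain to the ring B carbon next to its para oxygen. Only removal of three MOM ethers follows.
- The ring B partner is a catechol bis-MOM ether, ortho-metalated at the one unhindered position. The ring A partner is a phenol made from a 4-substituted phenyl MOM ether by ortho-lithiation, borylation and oxidation.
- The two quaternary centres have opposite configuration (ring A side chain 3R, ring B side chain 3S). Each is set by a copper-catalysed enantioselective SN2′ arylation of (2E,6E)-farnesyl diethyl phosphate, using the two enantiomers of one ligand.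
- No ring is formed. Ring A is bought as 1-bromo-4-(methoxymethoxy)benzene, ring B as 4-bromocatechol, and the C15 chain as farnesol.

Assumption: 1-bromo-4-(methoxymethoxy)benzene is bought as such; L is the carbene precursor 2-[(4S,5S)-3-(2,4,6-trimethylphenyl)-4,5-diphenyl-4,5-dihydroimidazol-3-ium-1-yl]benzenesulfonate, and (S,S)-L is taken to give the 3R product (if the sense is the reverse, the two ligand enantiomers are exchanged between steps 3 and 4).

**Route**

Step 1
Reactants: 1 (2E,6E)-farnesol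
Product: 2 diethyl (2E,6E)-3,7,11-trimethyldodeca-2,6,10-trien-1-yl phosphate (farnesyl diethyl phosphate)
Conditions: ClP(O)(OEt)2, Et3N, DMAP (cat.), CH2Cl2, 0 °C to rt
Reagents that add atoms: diethyl chlorophosphate, CCOP(=O)(Cl)OCC
Why: O-phosphorylation of the primary allylic alcohol under amine base with DMAP catalysis is fast and leaves the alkenes, including the 2E geometry that later fixes the face of attack, untouched.

Step 2
Reactants: 3 4-bromocatechol (4-bromobenzene-1,2-diol)
Product: 4 4-bromo-1,2-bis(methoxymethoxy)benzene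
Conditions: MOMCl, i-Pr2NEt, CH2Cl2, 0 °C to rt
Reagents that add atoms: chloromethyl methyl ether (MOMCl), COCCl
Why: Williamson-type O-alkylation of both phenols gives a bis-acetal that survives organolithium and organoaluminium chemistry, later directs ortho-lithiation and comes off under mild acid.

Step 3
Reactants: 5 1-bromo-4-(methoxymethoxy)benzene, 2 farnesyl diethyl phosphate
Product: 8 1-(methoxymethoxy)-4-[(3R,6E)-3,7,11-trimethyldodeca-1,6,10-trien-3-yl]benzene (ring A monomer), via ring A aryllithium 6 (not isolated), via ring A arylaluminium 7 (not isolated)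
Conditions: n-BuLi, THF, −78 °C; Et2AlCl, −78 °C to rt; then 2, CuCl2·2H2O (5 mol %), (S,S)-L (5.5 mol %, pre-stirred with Ag2O), THF, −30 °C
Reagents that add atoms: none
Why: Bromine–lithium exchange, transmetalation to aluminium and carbene–copper-catalysed enantioselective allylic substitution (SN2′ arylation of a γ,γ-disubstituted allylic phosphate) form the aryl–C3 bond and move the alkene to the vinyl position, the sulfonate-bridged (S,S)-carbene–copper complex delivering the aryl group to one face of the 2E alkene to set the 3R quaternary centre.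

Step 4
Reactants: 4 4-bromo-1,2-bis(methoxymethoxy)benzene, 2 farnesyl diethyl phosphate
Product: 11 1,2-bis(methoxymethoxy)-4-[(3S,6E)-3,7,11-trimethyldodeca-1,6,10-trien-3-yl]benzene (ring B monomer), via ring B aryllithium 9 (not isolated), via ring B arylaluminium 10 (not isolated)
Conditions: n-BuLi, THF, −78 °C; Et2AlCl, −78 °C to rt; then 2, CuCl2·2H2O (5 mol %), (R,R)-L (5.5 mol %, pre-stirred with Ag2O), THF, −30 °C
Reagents that add atoms: none
Why: The same enantioselective SN2′ allylic arylation run with the mirror-image ligand delivers the aryl group to the opposite face of the 2E alkene and so sets the 3S quaternary centre needed on ring B.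

Step 5
Reactants: 8 ring A monomer
Product: 14 2-(methoxymethoxy)-5-[(3R,6E)-3,7,11-trimethyldodeca-1,6,10-trien-3-yl]phenol, via ortho-lithiated ring A monomer 12 (not isolated), via dimethyl arylboronate 13 (not isolated)
Conditions: n-BuLi, TMEDA, THF, −20 to 0 °C; B(OMe)3, −78 °C to rt; then H2O2 (30 % aq.), NaOH (aq.), 0 °C to rt
Reagents that add atoms: hydrogen peroxide, OO
Why: Directed ortho-metalation by the MOM ether (the two ortho positions are equivalent), borate formation and alkaline peroxide oxidation of the aryl boronate (1,2-aryl shift from boron to oxygen) install the OH meta to the side chain without touching the unactivated alkenes or the quaternary centre.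

Step 6
Reactants: 11 ring B monomer, 14 ring A phenol
Product: 19 1,2-bis(methoxymethoxy)-3-{2-(methoxymethoxy)-5-[(3R,6E)-3,7,11-trimethyldodeca-1,6,10-trien-3-yl]phenoxy}-5-[(3S,6E)-3,7,11-trimethyldodeca-1,6,10-trien-3-yl]benzene, via ortho-lithiated ring B monomer 15 (not isolated), via ring B arylcopper 16 (not isolated), via lithium phenoxide of ring A 17 (not isolated), via lithium aryl(aryloxy)cuprate 18 (not isolated)
Conditions: 11: n-BuLi, TMEDA, THF, −20 to 0 °C; CuCl·2LiCl, −50 °C; add 14 pre-treated with n-BuLi (THF, −78 °C); chloranil, −78 to −40 °C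
Reagents that add atoms: none
Why: Proposed new method: MOM-directed ortho-lithiation of 11 occurs at the only acetal-flanked position not blocked by the quaternary carbon, and transmetalation to copper followed by addition of lithium phenoxide 17 should place both partners on one monovalent copper centre as a heteroleptic aryl(aryloxy)cuprate; two-electron oxidation by chloranil at −78 °C is expected to give an aryl(aryloxy) trivalent copper species that collapses by C(aryl)–O reductive elimination, the product-forming event of Chan–Lam and Ullmann ether syntheses, faster than ligand scrambling to biaryl; the closest known reaction type is the chloranil-mediated oxidative amination of lithium amidocuprates, which has not been shown for aryloxide partners or diaryl ether formation; no stereocentre is touched.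

Step 7
Reactants: 19 tris-MOM diaryl ether
Product: 20 3-{2-hydroxy-5-[(3R,6E)-3,7,11-trimethyldodeca-1,6,10-trien-3-yl]phenoxy}-5-[(3S,6E)-3,7,11-trimethyldodeca-1,6,10-trien-3-yl]benzene-1,2-diol (target)
Conditions: HCl (3 M aq.), MeOH–THF (degassed), Ar, 40 °C
Reagents that add atoms: none
Why: Acid-catalysed acetal exchange with methanol (MOM ether cleavage) frees the three phenols under conditions that isolated trisubstituted alkenes tolerate, and the fully substituted benzylic centres have no hydrogen and cannot epimerise.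

**Compound list**

1 | (2E,6E)-farnesol | OC/C=C(\C)CC/C=C(\C)CCC=C(C)C | starting material
2 | diethyl (2E,6E)-3,7,11-trimethyldodeca-2,6,10-trien-1-yl phosphate | CCOP(=O)(OCC)OC/C=C(\C)CC/C=C(\C)CCC=C(C)C | intermediate
3 | 4-bromocatechol | Oc1ccc(Br)cc1O | starting material
4 | 4-bromo-1,2-bis(methoxymethoxy)benzene | COCOc1ccc(Br)cc1OCOC | intermediate
5 | 1-bromo-4-(methoxymethoxy)benzene | COCOc1ccc(Br)cc1 | starting material
6 | [4-(methoxymethoxy)phenyl]lithium | [Li]c1ccc(OCOC)cc1 | intermediate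
7 | diethyl[4-(methoxymethoxy)phenyl]aluminium | CC[Al](CC)c1ccc(OCOC)cc1 | intermediate
8 | 1-(methoxymethoxy)-4-[(3R,6E)-3,7,11-trimethyldodeca-1,6,10-trien-3-yl]benzene | C=C[C@@](C)(CC/C=C(\C)CCC=C(C)C)c1ccc(OCOC)cc1 | intermediate
9 | [3,4-bis(methoxymethoxy)phenyl]lithium | [Li]c1ccc(OCOC)c(OCOC)c1 | intermediate
10 | diethyl[3,4-bis(methoxymethoxy)phenyl]aluminium | CC[Al](CC)c1ccc(OCOC)c(OCOC)c1 | intermediate
11 | 1,2-bis(methoxymethoxy)-4-[(3S,6E)-3,7,11-trimethyldodeca-1,6,10-trien-3-yl]benzene | C=C[C@](C)(CC/C=C(\C)CCC=C(C)C)c1ccc(OCOC)c(OCOC)c1 | intermediate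
12 | {2-(methoxymethoxy)-5-[(3R,6E)-3,7,11-trimethyldodeca-1,6,10-trien-3-yl]phenyl}lithium | C=C[C@@](C)(CC/C=C(\C)CCC=C(C)C)c1ccc(OCOC)c([Li])c1 | intermediate
13 | dimethyl {2-(methoxymethoxy)-5-[(3R,6E)-3,7,11-trimethyldodeca-1,6,10-trien-3-yl]phenyl}boronate | C=C[C@@](C)(CC/C=C(\C)CCC=C(C)C)c1ccc(OCOC)c(B(OC)OC)c1 | intermediate
14 | 2-(methoxymethoxy)-5-[(3R,6E)-3,7,11-trimethyldodeca-1,6,10-trien-3-yl]phenol | C=C[C@@](C)(CC/C=C(\C)CCC=C(C)C)c1ccc(OCOC)c(O)c1 | intermediate
15 | {2,3-bis(methoxymethoxy)-5-[(3S,6E)-3,7,11-trimethyldodeca-1,6,10-trien-3-yl]phenyl}lithium | C=C[C@](C)(CC/C=C(\C)CCC=C(C)C)c1cc([Li])c(OCOC)c(OCOC)c1 | intermediate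
16 | {2,3-bis(methoxymethoxy)-5-[(3S,6E)-3,7,11-trimethyldodeca-1,6,10-trien-3-yl]phenyl}copper | C=C[C@](C)(CC/C=C(\C)CCC=C(C)C)c1cc([Cu])c(OCOC)c(OCOC)c1 | intermediate
17 | lithium 2-(methoxymethoxy)-5-[(3R,6E)-3,7,11-trimethyldodeca-1,6,10-trien-3-yl]phenoxide | [Li+].C=C[C@@](C)(CC/C=C(\C)CCC=C(C)C)c1ccc(OCOC)c([O-])c1 | intermediate
18 | lithium {2,3-bis(methoxymethoxy)-5-[(3S,6E)-3,7,11-trimethyldodeca-1,6,10-trien-3-yl]phenyl}{2-(methoxymethoxy)-5-[(3R,6E)-3,7,11-trimethyldodeca-1,6,10-trien-3-yl]phenoxy}cuprate | [Li+].C=C[C@@](C)(CC/C=C(\C)CCC=C(C)C)c1ccc(OCOC)c(O[Cu-]c2cc([C@](C)(C=C)CC/C=C(\C)CCC=C(C)C)cc(OCOC)c2OCOC)c1 | intermediate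
19 | 1,2-bis(methoxymethoxy)-3-{2-(methoxymethoxy)-5-[(3R,6E)-3,7,11-trimethyldodeca-1,6,10-trien-3-yl]phenoxy}-5-[(3S,6E)-3,7,11-trimethyldodeca-1,6,10-trien-3-yl]benzene | C=C[C@@](C)(CC/C=C(\C)CCC=C(C)C)c1ccc(OCOC)c(Oc2cc([C@](C)(C=C)CC/C=C(\C)CCC=C(C)C)cc(OCOC)c2OCOC)c1 | intermediate
20 | 3-{2-hydroxy-5-[(3R,6E)-3,7,11-trimethyldodeca-1,6,10-trien-3-yl]phenoxy}-5-[(3S,6E)-3,7,11-trimethyldodeca-1,6,10-trien-3-yl]benzene-1,2-diol | C=C[C@@](C)(CC/C=C(\C)CCC=C(C)C)c1ccc(O)c(Oc2cc([C@](C)(C=C)CC/C=C(\C)CCC=C(C)C)cc(O)c2O)c1 | target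

**Step count and risks**

Total steps: 7. Longest linear sequence: 5 (steps 1, 3, 5, 6, 7).

Steps most likely to fail:

1. Step 6 (proposed new C–O coupling). The cuprate may scramble to biaryl, the phenoxide may be oxidised by chloranil, or 11 may simply be returned by protonation. The fallback uses known chemistry, sets out from 11 and comes back at 19. Lithiate 11 as in step 6 to 15, quench with B(Oi-Pr)3 and hydrolyse gently to {2,3-bis(methoxymethoxy)-5-[(3S,6E)-3,7,11-trimethyldodeca-1,6,10-trien-3-yl]phenyl}boronic acid F1. Then couple F1 with phenol 14 by a Chan–Lam O-arylation (Cu(OAc)2, pyridine, 4 Å molecular sieves, CH2Cl2, dry air, rt) to give 19.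

2. Step 3 (step 4 shares the risk). The enantiomeric ratio or the SN2′ selectivity may be too low on the long farnesyl chain, and any leakage ends up as inseparable remote diastereomers of 20. The fallback replaces asymmetric catalysis by a racemic synthesis with resolution that uses both antipodes. It sets out from 7 (made from 5 as in step 3) and 2, comes back at 14 and also delivers 11.
   - Run the SN2′ arylation with an achiral carbene (1,3-bis(2,4,6-trimethylphenyl)imidazolinium chloride, CuCl2·2H2O, THF, −30 °C) to give racemic 1-(methoxymethoxy)-4-[(6E)-3,7,11-trimethyldodeca-1,6,10-trien-3-yl]benzene F2.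
   - Apply the step 5 sequence, through the racemic ortho-lithiated arene {2-(methoxymethoxy)-5-[(6E)-3,7,11-trimethyldodeca-1,6,10-trien-3-yl]phenyl}lithium F3 and the racemic dimethyl {2-(methoxymethoxy)-5-[(6E)-3,7,11-trimethyldodeca-1,6,10-trien-3-yl]phenyl}boronate F4, to reach racemic 2-(methoxymethoxy)-5-[(6E)-3,7,11-trimethyldodeca-1,6,10-trien-3-yl]phenol F5.
   - Resolve F5 by preparative chiral SFC on an amylose tris(3,5-dimethylphenylcarbamate) phase. The R enantiomer is 14.
   - Protect the other enantiomer, 2-(methoxymethoxy)-5-[(3S,6E)-3,7,11-trimethyldodeca-1,6,10-trien-3-yl]phenol F6, with MOMCl and i-Pr2NEt to give 11. Steps 2 and 4 are then not needed.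

3. Step 7 (global MOM removal). Protic acid may hydrate or cyclise the trisubstituted alkenes, and the electron-rich product oxidises easily. The fallback avoids Brønsted acid by an aprotic silyl exchange; it sets out from 19 and comes back at 20. Treat 19 with TMSOTf and 2,2′-bipyridyl (CH2Cl2, 0 °C to rt) to convert the three aryl MOM ethers into the tris(trimethylsilyl) ether 1,2-bis(trimethylsilyloxy)-3-{2-(trimethylsilyloxy)-5-[(3R,6E)-3,7,11-trimethyldodeca-1,6,10-trien-3-yl]phenoxy}-5-[(3S,6E)-3,7,11-trimethyldodeca-1,6,10-trien-3-yl]benzene F7. Hydrolyse F7 with water in THF at rt under argon to give 20.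

**Further compounds**

F1 | step 6 | {2,3-bis(methoxymethoxy)-5-[(3S,6E)-3,7,11-trimethyldodeca-1,6,10-trien-3-yl]phenyl}boronic acid | C=C[C@](C)(CC/C=C(\C)CCC=C(C)C)c1cc(B(O)O)c(OCOC)c(OCOC)c1
F2 | step 3 | racemic 1-(methoxymethoxy)-4-[(6E)-3,7,11-trimethyldodeca-1,6,10-trien-3-yl]benzene | C=CC(C)(CC/C=C(\C)CCC=C(C)C)c1ccc(OCOC)cc1
F3 | step 3 | racemic {2-(methoxymethoxy)-5-[(6E)-3,7,11-trimethyldodeca-1,6,10-trien-3-yl]phenyl}lithium | C=CC(C)(CC/C=C(\C)CCC=C(C)C)c1ccc(OCOC)c([Li])c1
F4 | step 3 | racemic dimethyl {2-(methoxymethoxy)-5-[(6E)-3,7,11-trimethyldodeca-1,6,10-trien-3-yl]phenyl}boronate | C=CC(C)(CC/C=C(\C)CCC=C(C)C)c1ccc(OCOC)c(B(OC)OC)c1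
F5 | step 3 | racemic 2-(methoxymethoxy)-5-[(6E)-3,7,11-trimethyldodeca-1,6,10-trien-3-yl]phenol | C=CC(C)(CC/C=C(\C)CCC=C(C)C)c1ccc(OCOC)c(O)c1
F6 | step 3 | 2-(methoxymethoxy)-5-[(3S,6E)-3,7,11-trimethyldodeca-1,6,10-trien-3-yl]phenol | C=C[C@](C)(CC/C=C(\C)CCC=C(C)C)c1ccc(OCOC)c(O)c1
F7 | step 7 | 1,2-bis(trimethylsilyloxy)-3-{2-(trimethylsilyloxy)-5-[(3R,6E)-3,7,11-trimethyldodeca-1,6,10-trien-3-yl]phenoxy}-5-[(3S,6E)-3,7,11-trimethyldodeca-1,6,10-trien-3-yl]benzene | C=C[C@@](C)(CC/C=C(\C)CCC=C(C)C)c1ccc(O[Si](C)(C)C)c(Oc2cc([C@](C)(C=C)CC/C=C(\C)CCC=C(C)C)cc(O[Si](C)(C)C)c2O[Si](C)(C)C)c1
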